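**Plan**
- Feature: in the oxolane (O1, C2 aryl, C3 methyl, C4 side arm, C5), C5 is a lone OCH2 carbon bonded only to O1 and C4. The C3 methyl and the C4 carbinol arm (C7′) are cis. The ring therefore corresponds to H (to C3) and CHO (to C4) added to one face of a Z C3=C4 alkene, with the C2 hydroxyl trapping the formyl carbon.
- Cuts: O1–C5 and C4–C5 (C5 comes from CO), then C3–CH3 (cross-coupling), then C2–C3 and C4–C7′ (acetylene placed between two veratraldehyde units).
- Forward: C7′–C4 is joined first, then C3–C2. The alkyne becomes the Z-trisubstituted alkene by syn-hydrostannation and methyl Stille coupling. The only ring then closes as a lactol, and C5 deoxygenation and desilylation finish the route.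
- Stereochemistry: C7′ and C2 come from two BINOL–Ti-catalysed alkynylations run with opposite ligand enantiomers. C3 and C4 arise together from a suprafacial addition whose face is chosen by a C2–O–P–Rh tether under A1,3 strain.

Key step: step 7

Remark on labels: O1, C2–C5 and C7′ are the target's oxolane labels and are used for all intermediates. The R/S changes along 4, 6, 8, 10, 11, 14 and 15 come only from CIP ranking; no bond at C2 or C7′ is broken once it is made.
Assumption: (S)-BINOL/Ti is taken to deliver an alkynyl group to the Si face of veratraldehyde, as with benzaldehyde. Both ligand enantiomers are used, so a reversed sense would only swap them between steps 1 and 4.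

**Step 1**
Reactants: 1 veratraldehyde (3,4-dimethoxybenzaldehyde); 2 trimethylsilylacetylene
Product: 4 (S)-1-(3,4-dimethoxyphenyl)-3-(trimethylsilyl)prop-2-yn-1-ol, via ethyl(trimethylsilylethynyl)zinc 3 (not isolated)
Conditions: 2, Et2Zn, (R)-BINOL (20 mol %), Cy2NH (5 mol %), Et2O, rt; Ti(OiPr)4 (50 mol %); then 1, rt; aq NH4Cl
Reagents that add atoms: none
Why: Catalytic asymmetric alkynylzinc addition (BINOL–Ti type) works best with aromatic aldehydes, and the (R)-ligand should send the alkynyl group to the Re face of 1 and so set C7′.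

**Step 2**
Reactants: 4 (S)-1-(3,4-dimethoxyphenyl)-3-(trimethylsilyl)prop-2-yn-1-ol
Product: 5 (S)-tert-butyl{[1-(3,4-dimethoxyphenyl)-3-(trimethylsilyl)prop-2-yn-1-yl]oxy}dimethylsilane
Conditions: TBSCl, imidazole, DMF, rt
Reagents that add atoms: tert-butyldimethylsilyl chloride, CC(C)(C)[Si](C)(C)Cl
Why: Standard O-silylation leaves C7′ untouched, and TBS is chosen because it survives carbonate, organozinc, Pd/Sn and Rh/CO/H2 conditions and is bulky enough to steer step 5.

**Step 3**
Reactants: 5 (S)-tert-butyl{[1-(3,4-dimethoxyphenyl)-3-(trimethylsilyl)prop-2-yn-1-yl]oxy}dimethylsilane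
Product: 6 (R)-tert-butyl{[1-(3,4-dimethoxyphenyl)prop-2-yn-1-yl]oxy}dimethylsilane
Conditions: K2CO3 (0.2 equiv), MeOH, rt
Reagents that add atoms: none
Why: Carbonate-catalysed methanolysis cleaves the alkynyl C–SiMe3 bond much faster than the hindered O–TBS bond, and the geometry at C7′ is unchanged.

**Step 4**
Reactants: 6 (R)-tert-butyl{[1-(3,4-dimethoxyphenyl)prop-2-yn-1-yl]oxy}dimethylsilane; 1 veratraldehyde
Product: 8 (1R,4S)-4-(tert-butyldimethylsilyloxy)-1,4-bis(3,4-dimethoxyphenyl)but-2-yn-1-ol, via ethylzinc acetylide 7 (not isolated)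
Conditions: 6 (1.3 equiv), Et2Zn, (S)-BINOL (20 mol %), Cy2NH (5 mol %), Et2O, rt; Ti(OiPr)4 (50 mol %); then 1, rt; aq NH4Cl
Reagents that add atoms: none
Why: This is the same asymmetric alkynylzinc addition with the antipodal ligand; C7′ lies far away across a linear alkyne, so the catalyst alone should set C2 by Si-face attack and give the unlike (meso-type) array.

**Step 5**
Reactants: 8 (1R,4S)-4-(tert-butyldimethylsilyloxy)-1,4-bis(3,4-dimethoxyphenyl)but-2-yn-1-ol; 9 tributyltin hydride
Product: 10 (1R,4R,E)-4-(tert-butyldimethylsilyloxy)-1,4-bis(3,4-dimethoxyphenyl)-2-(tributylstannyl)but-2-en-1-ol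
Conditions: Bu3SnH (slow addition), PdCl2(PPh3)2 (3 mol %), THF, 0 °C to rt; Et3N-washed silica
Reagents that add atoms: tributyltin hydride (9), CCCC[SnH](CCCC)CCCC
Why: Pd(0)-catalysed hydrostannation is a strict syn addition, so C2 and C7′ end up cis on the alkene, and tin should go to C3 because a free propargylic hydroxyl draws it near while a bulky propargylic silyl ether pushes it away, two trends that reinforce each other in 8.

**Step 6**
Reactants: 10 (1R,4R,E)-4-(tert-butyldimethylsilyloxy)-1,4-bis(3,4-dimethoxyphenyl)-2-(tributylstannyl)but-2-en-1-ol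
Product: 11 (1S,4R,Z)-4-(tert-butyldimethylsilyloxy)-1,4-bis(3,4-dimethoxyphenyl)-2-methylbut-2-en-1-ol
Conditions: MeI, Pd(PPh3)4 (5 mol %), CuTC, [Bu4N][Ph2PO2], DMF, rt
Reagents that add atoms: iodomethane, CI
Why: In this copper-assisted Stille–Migita methylation of an α-hydroxy alkenylstannane, Sn-to-Cu exchange (driven by phosphinate capture of the tin) and Pd-catalysed coupling both retain the alkene geometry, and the near-neutral medium spares the acid-labile allylic benzylic alcohol.

**Step 7**
Reactants: 11 (1S,4R,Z)-4-(tert-butyldimethylsilyloxy)-1,4-bis(3,4-dimethoxyphenyl)-2-methylbut-2-en-1-ol; 12 carbon monoxide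
Product: 14 (3S,4S,5S)-3-[(R)-(tert-butyldimethylsilyloxy)(3,4-dimethoxyphenyl)methyl]-5-(3,4-dimethoxyphenyl)-4-methyloxolan-2-ol (both anomers), via γ-hydroxy aldehyde 13 (not isolated)
Conditions: Rh(CO)2(acac) (5 mol %), Ph2POMe (20 mol %), CO/H2 1:1 (40 bar), 4 Å MS, THF, 50 °C
Reagents that add atoms: carbon monoxide (12), [C-]#[O+]
Why: Proposed new method: exchange of the methoxy group of Ph2POMe for the C2–OH of 11 ties a Rh–H centre to O1, hydrometalation then puts H on C3 and Rh on C4 through a six-membered P,C-chelate, CO insertion and hydrogenolysis give 13, and the phosphinite passes to the next molecule of 11. The closest known reaction type is the hydroformylation of 2-substituted (1,1-disubstituted) allylic and of homoallylic alcohols to γ-lactols under a reversibly bound phosphinite, together with phosphine-tethered hydroformylation of Z-1,2-disubstituted allylic ethers; an acyclic Z-trisubstituted alkene between two branched carbinol carbons has not been shown, hence the label. The single ring closes when the released C2–OH adds 5-exo-trig to the formyl carbon (O1–C5), and the anomeric centre so formed is uncontrolled and is erased in step 8. C3 and C4 are created together by suprafacial addition to the Z-alkene, which makes them cis, and the face is chosen by C2: A1,3 strain with the cis C7′ substituent holds the C2–H bond in the alkene plane, so the O–P–Rh arm reaches only the face that leaves the methyl group trans to the C2 aryl group, the face on which C7′ also shows its oxygen and not its aryl group. The required regioselectivity (formyl on C4) is secured by the chelate size and by the reluctance of a tertiary C3–Rh alkyl to form and to carbonylate. Chemoselectivity over β-hydride elimination (alkene migration) and over ionisation of the allylic benzylic alcohol rests on the high CO pressure, the moderate temperature and the neutral medium.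

**Step 8**
Reactants: 14 (3S,4S,5S)-3-[(R)-(tert-butyldimethylsilyloxy)(3,4-dimethoxyphenyl)methyl]-5-(3,4-dimethoxyphenyl)-4-methyloxolan-2-ol
Product: 15 tert-butyl{(R)-(3,4-dimethoxyphenyl)[(3R,4S,5S)-5-(3,4-dimethoxyphenyl)-4-methyloxolan-3-yl]methoxy}dimethylsilane
Conditions: Et3SiH (5 equiv), BF3·OEt2, CH2Cl2, −78 °C; Et3N then aq NaHCO3 at −78 °C
Reagents that add atoms: none
Why: In this ionic (Kursanov–Parnes type) lactol reduction BF3 ionises the anomeric OH to a ring oxocarbenium ion that the silane traps, C5 becomes a CH2 so no stereocentre is at stake, and at −78 °C the hindered, weakly basic OTBS oxygen and the C2–O1 bond should stay intact.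

**Step 9**
Reactants: 15 tert-butyl{(R)-(3,4-dimethoxyphenyl)[(3R,4S,5S)-5-(3,4-dimethoxyphenyl)-4-methyloxolan-3-yl]methoxy}dimethylsilane
Product: 16 (R)-(3,4-dimethoxyphenyl)[(3R,4S,5S)-5-(3,4-dimethoxyphenyl)-4-methyloxolan-3-yl]methanol (target)
Conditions: TBAF, THF, 0 °C to rt
Reagents that add atoms: none
Why: Fluoride-induced desilylation breaks only the Si–O bond, so C7′ keeps its configuration and no acid reaches the two benzylic C–O bonds.

**Compound list**
1 | veratraldehyde (3,4-dimethoxybenzaldehyde) | COc1ccc(C=O)cc1OC | starting material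
2 | trimethylsilylacetylene | C#C[Si](C)(C)C | starting material
3 | ethyl[(trimethylsilyl)ethynyl]zinc | CC[Zn]C#C[Si](C)(C)C | intermediate
4 | (S)-1-(3,4-dimethoxyphenyl)-3-(trimethylsilyl)prop-2-yn-1-ol | C[Si](C)(C)C#C[C@@H](O)c1ccc(OC)c(OC)c1 | intermediate
5 | (S)-tert-butyl{[1-(3,4-dimethoxyphenyl)-3-(trimethylsilyl)prop-2-yn-1-yl]oxy}dimethylsilane | C[Si](C)(C)C#C[C@@H](O[Si](C)(C)C(C)(C)C)c1ccc(OC)c(OC)c1 | intermediate
6 | (R)-tert-butyl{[1-(3,4-dimethoxyphenyl)prop-2-yn-1-yl]oxy}dimethylsilane | C#C[C@@H](O[Si](C)(C)C(C)(C)C)c1ccc(OC)c(OC)c1 | intermediate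
7 | [(S)-3-(tert-butyldimethylsilyloxy)-3-(3,4-dimethoxyphenyl)prop-1-yn-1-yl](ethyl)zinc | CC[Zn]C#C[C@@H](O[Si](C)(C)C(C)(C)C)c1ccc(OC)c(OC)c1 | intermediate
8 | (1R,4S)-4-(tert-butyldimethylsilyloxy)-1,4-bis(3,4-dimethoxyphenyl)but-2-yn-1-ol | COc1ccc(cc1OC)[C@@H](O)C#C[C@@H](O[Si](C)(C)C(C)(C)C)c2ccc(OC)c(OC)c2 | intermediate
9 | tributyltin hydride | CCCC[SnH](CCCC)CCCC | starting material
10 | (1R,4R,E)-4-(tert-butyldimethylsilyloxy)-1,4-bis(3,4-dimethoxyphenyl)-2-(tributylstannyl)but-2-en-1-ol | COc1ccc(cc1OC)[C@@H](O)/C([Sn](CCCC)(CCCC)CCCC)=C\[C@@H](O[Si](C)(C)C(C)(C)C)c2ccc(OC)c(OC)c2 | intermediate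
11 | (1S,4R,Z)-4-(tert-butyldimethylsilyloxy)-1,4-bis(3,4-dimethoxyphenyl)-2-methylbut-2-en-1-ol | COc1ccc(cc1OC)[C@@H](O)/C(C)=C\[C@@H](O[Si](C)(C)C(C)(C)C)c2ccc(OC)c(OC)c2 | intermediate
12 | carbon monoxide | [C-]#[O+] | starting material
13 | (2S,3S,4S)-2-[(R)-(tert-butyldimethylsilyloxy)(3,4-dimethoxyphenyl)methyl]-4-(3,4-dimethoxyphenyl)-4-hydroxy-3-methylbutanal | COc1ccc(cc1OC)[C@@H](O)[C@@H](C)[C@H](C=O)[C@@H](O[Si](C)(C)C(C)(C)C)c2ccc(OC)c(OC)c2 | intermediate
14 | (3S,4S,5S)-3-[(R)-(tert-butyldimethylsilyloxy)(3,4-dimethoxyphenyl)methyl]-5-(3,4-dimethoxyphenyl)-4-methyloxolan-2-ol (both anomers) | COc1ccc(cc1OC)[C@H]2OC(O)[C@H]([C@@H](O[Si](C)(C)C(C)(C)C)c3ccc(OC)c(OC)c3)[C@@H]2C | intermediate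
15 | tert-butyl{(R)-(3,4-dimethoxyphenyl)[(3R,4S,5S)-5-(3,4-dimethoxyphenyl)-4-methyloxolan-3-yl]methoxy}dimethylsilane | COc1ccc([C@H]2OC[C@H]([C@@H](O[Si](C)(C)C(C)(C)C)c3ccc(OC)c(OC)c3)[C@@H]2C)cc1OC | intermediate
16 | (R)-(3,4-dimethoxyphenyl)[(3R,4S,5S)-5-(3,4-dimethoxyphenyl)-4-methyloxolan-3-yl]methanol | COc1ccc([C@H]2OC[C@H]([C@@H](O)c3ccc(OC)c(OC)c3)[C@@H]2C)cc1OC | target

Total step count: 9. Longest linear sequence: 9 steps (from veratraldehyde).

**Steps most likely to fail**

First, step 7.
- What may go wrong: the crowded trisubstituted alkene may insert into Rh–H too slowly. Undirected background addition (loss of facial control), β-hydride or β-silyloxy elimination from the C4–Rh alkyl, or [2,3]-rearrangement of the allylic phosphinite (loss of ligand) could then take over.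
- Fallback: it uses known chemistry, still draws C5 from CO, and sets out from 11.
- Hydroboration with 9-BBN (2.2 equiv, THF, rt to reflux; the first equivalent caps the C2–OH) is a syn addition that places boron on the less substituted C4.
- With A1,3-locked Z-allylic alcohols the borane attacks anti to the aryl groups, which is the same face as in step 7. This should give the bis(9-BBN) adduct F1.
- Reductive carbonylation of this borane (CO 1 atm, K(iPrO)3BH, THF, 0 °C), then buffered H2O2 (pH 7), moves C4 from boron to carbon with retention. It frees hydroxy aldehyde 13, which closes to 14, where the route is rejoined.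

Second, step 5.
- What may go wrong: tin may be placed with poor regioselectivity between the two oxygen-flanked alkyne carbons, and the hydride may be lost by Pd-catalysed dimerisation.
- Fallback: it sets out from 8 and replaces steric bias by an alkoxide tether.
- After deprotonation (MeLi, THF), Cp2Zr(H)Cl adds syn with zirconium next to the lithium alkoxide. Iodinolysis (I2, −78 °C) should then give the (E)-vinyl iodide F2.
- Negishi coupling (Me2Zn, PdCl2(dppf), THF) with retention returns to the route at 11, by-passing 10.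

Third, step 8.
- What may go wrong: the Lewis acid may ionise the electron-rich benzylic C7′–O or C2–O1 bond. That would lead to over-reduction, Friedel–Crafts closure or epimerisation. The silyl group may also be lost.
- Fallback: it avoids any cation and sets out from 14.
- NaBH4 (MeOH/THF, 0 °C) opens the lactol to the 1,4-diol F3.
- Selective sulfonylation of the primary hydroxyl (TsCl 1.05 equiv, Et3N, cat. DMAP, CH2Cl2, 0 °C) should give the primary tosylate F4.
- NaH in THF then closes O1–C5 by a 5-exo-tet Williamson displacement at the CH2 carbon, which touches no stereocentre. The route is rejoined at 15.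

**Further compounds**
F1 | step 7 | (2S,3S,4S,7′R)-C4-(9-borabicyclo[3.3.1]nonan-9-yl) adduct of 11, with the C2 oxygen bound as its 9-BBN borinate (H on C3 and B on C4 on the former oxygen face) | COc1ccc(cc1OC)[C@@H](OB2C3CCCC2CCC3)[C@@H](C)[C@H](B2C3CCCC2CCC3)[C@@H](O[Si](C)(C)C(C)(C)C)c2ccc(OC)c(OC)c2
F2 | step 5 | (1R,4R,E)-4-(tert-butyldimethylsilyloxy)-1,4-bis(3,4-dimethoxyphenyl)-2-iodobut-2-en-1-ol | COc1ccc(cc1OC)[C@@H](O)/C(I)=C\[C@@H](O[Si](C)(C)C(C)(C)C)c2ccc(OC)c(OC)c2
F3 | step 8 | (1S,2S,3R)-3-[(R)-(tert-butyldimethylsilyloxy)(3,4-dimethoxyphenyl)methyl]-1-(3,4-dimethoxyphenyl)-2-methylbutane-1,4-diol | COc1ccc(cc1OC)[C@@H](O)[C@@H](C)[C@H](CO)[C@@H](O[Si](C)(C)C(C)(C)C)c2ccc(OC)c(OC)c2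
F4 | step 8 | (2R,3S,4S)-2-[(R)-(tert-butyldimethylsilyloxy)(3,4-dimethoxyphenyl)methyl]-4-(3,4-dimethoxyphenyl)-4-hydroxy-3-methylbutyl 4-methylbenzenesulfonate | COc1ccc(cc1OC)[C@@H](O)[C@@H](C)[C@H](COS(=O)(=O)c2ccc(C)cc2)[C@@H](O[Si](C)(C)C(C)(C)C)c3ccc(OC)c(OC)c3
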